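**Strategy.** Ring C of the flavanone (O1–C2–C3–C4–C4a–C8a) is opened across C2–C3 and O1–C8a. C2 and O1 then come from one aldehyde C=O, and C3/C8a from an ortho-fluoro acetophenone whose C4 ketone activates C8a–F. In one pot, a catalytic enantioselective Mukaiyama aldol joins C3 to C2 and sets the (2S) centre. Fluoride then releases the C2 alkoxide, which displaces the fluoride at C8a (SNAr) to close ring C; the C2–O bond is never broken. The precursors are a benzyl-protected 3-(4-formylphenoxy)kaempferol and the enol silane of 2-fluoro-4,6-bis(benzyloxy)acetophenone. Hydrogenolysis ends the route.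

Key step: step 7

Remark: ketone 1 is taken as a commercial material, and the D-tryptophan-derived oxazaborolidinone is assumed to direct attack to the Si face of the aldehyde; if a test aldol shows the opposite sense, the L-antipode is used and nothing else changes.

Step 1
Reactants: 1 1-[2,4-bis(benzyloxy)-6-hydroxyphenyl]ethan-1-one; 2 4-(benzyloxy)benzaldehyde
Product: 3 (E)-1-[2,4-bis(benzyloxy)-6-hydroxyphenyl]-3-[4-(benzyloxy)phenyl]prop-2-en-1-one
Conditions: KOH (50% aq), EtOH/THF, rt
Reagents that add atoms: none
Why: Claisen–Schmidt (crossed aldol) condensation of the methyl ketone enolate with a non-enolisable aldehyde, with dehydration to the (E)-enone under thermodynamic control.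

Step 2
Reactants: 3 (E)-2'-hydroxychalcone
Product: 4 5,7-bis(benzyloxy)-2-[4-(benzyloxy)phenyl]-3-hydroxy-4H-chromen-4-one
Conditions: 30% H2O2, NaOH (aq), MeOH/THF, 0 °C to rt
Reagents that add atoms: hydrogen peroxide, OO
Why: Algar–Flynn–Oyamada oxidation, in which alkaline peroxide should convert the 2'-hydroxychalcone through the dihydroflavonol into the flavonol, the electron-rich 4-benzyloxyphenyl ring favouring six-membered closure at the β-carbon.

Step 3
Reactants: 4 tri-O-benzyl flavonol; 5 4-fluorobenzaldehyde
Product: 6 4-({5,7-bis(benzyloxy)-2-[4-(benzyloxy)phenyl]-4-oxo-4H-chromen-3-yl}oxy)benzaldehyde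
Conditions: K2CO3, DMF, 100 °C, argon
Reagents that add atoms: none
Why: SNAr etherification, in which the potassium salt of the only free hydroxyl (the enolic 3-OH) displaces fluoride para to the formyl group; argon excludes base-mediated oxygenolysis of the flavonol.

Step 4
Reactants: 7 5-fluorobenzene-1,3-diol
Product: 8 1-(2-fluoro-4,6-dihydroxyphenyl)ethan-1-one
Conditions: AcOH, BF3·OEt2 (Lewis acid promoter), 90 °C; then H2O
Reagents that add atoms: acetic acid, CC(=O)O
Why: Friedel–Crafts (Nencki-type) C-acylation of a resorcinol, expected ortho to one hydroxyl and para to the other at the less hindered C4 (the orcinol pattern) and not between the two hydroxyls, giving the chelated ortho-hydroxy ketone.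

Step 5
Reactants: 8 1-(2-fluoro-4,6-dihydroxyphenyl)ethan-1-one
Product: 9 1-[2,4-bis(benzyloxy)-6-fluorophenyl]ethan-1-one
Conditions: BnBr, K2CO3, DMF, 60 °C
Reagents that add atoms: benzyl bromide, BrCc1ccccc1
Why: Williamson ether synthesis, in which both phenols are alkylated in warm DMF (the chelated ortho-hydroxyl last) while the C–F bond is left alone by the weakly nucleophilic carbonate medium.

Step 6
Reactants: 9 1-[2,4-bis(benzyloxy)-6-fluorophenyl]ethan-1-one
Product: 10 {[1-(2,4-bis(benzyloxy)-6-fluorophenyl)ethenyl]oxy}trimethylsilane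
Conditions: TMSOTf, Et3N, CH2Cl2, 0 °C
Reagents that add atoms: trimethylsilyl triflate, C[Si](C)(C)OS(=O)(=O)C(F)(F)F
Why: Soft enolisation and O-silylation of a methyl ketone with a single enolisable position gives the terminal trimethylsilyl enol ether, used crude after removal of the ammonium salt.

Step 7
Reactants: 6 3-(4-formylphenoxy)flavone aldehyde; 10 trimethylsilyl enol ether (1.3 equiv)
Product: 12 (2S)-5,7-bis(benzyloxy)-2-[4-({5,7-bis(benzyloxy)-2-[4-(benzyloxy)phenyl]-4-oxo-4H-chromen-3-yl}oxy)phenyl]chroman-4-one, via silyl aldol ether 11 (not isolated)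
Conditions: (i) B-n-butyl oxazaborolidinone from N-tosyl-D-tryptophan (20 mol%), EtCN/CH2Cl2, −78 °C; (ii) TBAT (0.5 equiv, sub-stoichiometric), DMF, −40 to 0 °C, same pot
Reagents that add atoms: none
Why: Stage (i) is a chiral oxazaborolidinone-catalysed Mukaiyama aldol in which the boron Lewis acid binds the formyl group of 6 and the enol silane 10 attacks through an open transition state with silyl transfer to give 11, so the C3–C2 bond and the C2 stereocentre arise together; stage (ii) is a fluoride-triggered intramolecular SNAr in which the liberated C2 alkoxide adds to the C–F carbon ortho to the ketone (Meisenheimer anion delocalised into the C4 carbonyl) and expels fluoride, which leaves with the silyl group as Me3SiF and carries the chain, so the O1–C8a bond forms without the C2–O bond being broken. The closest known reaction types are the catalytic asymmetric Mukaiyama aldol of aryl methyl ketone enol silanes with aldehydes and the alkoxide SNAr ring closure of ortho-fluoroaryl ketones used for chromones and xanthones. Ring C closes as a six-membered ring by addition–elimination at the sp2 C–F carbon (6-exo-trig type attack). The configuration at C2 is controlled by the catalyst alone: the antipode that shields the Re face of the bound aldehyde is used, so that Si-face attack gives the (S)-aldolate, which is carried unchanged into (2S)-12. The step needs face selectivity, secured by the catalyst and by full consumption of 6 before fluoride is added so that no uncatalysed aldol can follow. It also needs SNAr to be faster than retro-aldol or ring opening by C3 enolisation, which the ortho-keto activation, the meta position of both benzyloxy groups relative to the C–F carbon, anhydrous sub-stoichiometric fluoride and low temperature should secure.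

Step 8
Reactants: 12 (2S)-penta-O-benzyl flavanone
Product: 13 (2S)-5,7-dihydroxy-2-[4-({5,7-dihydroxy-2-(4-hydroxyphenyl)-4-oxo-4H-chromen-3-yl}oxy)phenyl]chroman-4-one
Conditions: H2 (1 atm), 10% Pd/C, THF/MeOH, rt
Reagents that add atoms: none
Why: Catalytic hydrogenolysis of the five aryl benzyl ethers under neutral conditions, which should leave the flavonol C2=C3 bond, both aryl ketones and the diaryl ether intact and involves no base that could open the flavanone and racemise C2.

**Compound list**

1 | 1-[2,4-bis(benzyloxy)-6-hydroxyphenyl]ethan-1-one | CC(=O)c1c(O)cc(OCc2ccccc2)cc1OCc1ccccc1 | starting material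
2 | 4-(benzyloxy)benzaldehyde | O=Cc1ccc(OCc2ccccc2)cc1 | starting material
3 | (E)-1-[2,4-bis(benzyloxy)-6-hydroxyphenyl]-3-[4-(benzyloxy)phenyl]prop-2-en-1-one | O=C(/C=C/c1ccc(OCc2ccccc2)cc1)c1c(O)cc(OCc2ccccc2)cc1OCc1ccccc1 | intermediate
4 | 5,7-bis(benzyloxy)-2-[4-(benzyloxy)phenyl]-3-hydroxy-4H-chromen-4-one | O=c1c(O)c(-c2ccc(OCc3ccccc3)cc2)oc2cc(OCc3ccccc3)cc(OCc3ccccc3)c12 | intermediate
5 | 4-fluorobenzaldehyde | O=Cc1ccc(F)cc1 | starting material
6 | 4-({5,7-bis(benzyloxy)-2-[4-(benzyloxy)phenyl]-4-oxo-4H-chromen-3-yl}oxy)benzaldehyde | O=Cc1ccc(Oc2c(-c3ccc(OCc4ccccc4)cc3)oc3cc(OCc4ccccc4)cc(OCc4ccccc4)c3c2=O)cc1 | intermediate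
7 | 5-fluorobenzene-1,3-diol | Oc1cc(O)cc(F)c1 | starting material
8 | 1-(2-fluoro-4,6-dihydroxyphenyl)ethan-1-one | CC(=O)c1c(O)cc(O)cc1F | intermediate
9 | 1-[2,4-bis(benzyloxy)-6-fluorophenyl]ethan-1-one | CC(=O)c1c(F)cc(OCc2ccccc2)cc1OCc1ccccc1 | intermediate
10 | {[1-(2,4-bis(benzyloxy)-6-fluorophenyl)ethenyl]oxy}trimethylsilane | C=C(O[Si](C)(C)C)c1c(F)cc(OCc2ccccc2)cc1OCc1ccccc1 | intermediate
11 | (3S)-1-[2,4-bis(benzyloxy)-6-fluorophenyl]-3-[4-({5,7-bis(benzyloxy)-2-[4-(benzyloxy)phenyl]-4-oxo-4H-chromen-3-yl}oxy)phenyl]-3-(trimethylsilyloxy)propan-1-one | O=C(C[C@@H](c1ccc(Oc2c(-c3ccc(OCc4ccccc4)cc3)oc3cc(OCc4ccccc4)cc(OCc4ccccc4)c3c2=O)cc1)O[Si](C)(C)C)c1c(F)cc(OCc2ccccc2)cc1OCc1ccccc1 | intermediate (not isolated)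
12 | (2S)-5,7-bis(benzyloxy)-2-[4-({5,7-bis(benzyloxy)-2-[4-(benzyloxy)phenyl]-4-oxo-4H-chromen-3-yl}oxy)phenyl]chroman-4-one | O=C1C[C@@H](c2ccc(Oc3c(-c4ccc(OCc5ccccc5)cc4)oc4cc(OCc5ccccc5)cc(OCc5ccccc5)c4c3=O)cc2)Oc2cc(OCc3ccccc3)cc(OCc3ccccc3)c21 | intermediate
13 | (2S)-5,7-dihydroxy-2-[4-({5,7-dihydroxy-2-(4-hydroxyphenyl)-4-oxo-4H-chromen-3-yl}oxy)phenyl]chroman-4-one | O=C1C[C@@H](c2ccc(Oc3c(-c4ccc(O)cc4)oc4cc(O)cc(O)c4c3=O)cc2)Oc2cc(O)cc(O)c21 | target

**Step count.** Total: 8 steps. Longest linear sequence: 5 steps (1 → 2 → 3 → 7 → 8, or 4 → 5 → 6 → 7 → 8).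

**Steps most likely to fail**

1. Step 7. Enantiopurity may erode once fluoride is added, through retro-aldol and non-selective re-addition or through base-induced opening of the product at C2–O1. The SNAr may also be too slow on the electron-rich ring, so that the aldolate dehydrates, and the flavone carbonyl may inhibit the boron catalyst. Fallback: setting out from 6, a Claisen–Schmidt condensation with the starting ketone 1 (KOH, EtOH/THF, rt) should give the 2'-hydroxychalcone F1. NaOAc in refluxing EtOH should then close ring C by intramolecular oxa-Michael addition (O1–C2 bond) to the racemic flavanone F2. Preparative HPLC on a polysaccharide chiral stationary phase should deliver the (2S)-enantiomer, which is 12, where the route is rejoined.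

2. Step 2. The 6'-benzyloxy group may divert the oxidative cyclisation to five-membered closure at the α-carbon (aurone formation), and over-oxidation may lower the return. Fallback: setting out from 3, oxidative cyclisation with catalytic I2 in DMSO at 120 °C should give the flavone F3. Dimethyldioxirane in acetone/CH2Cl2 at 0 °C should convert it into the 2,3-epoxide F4, and catalytic p-TsOH should open this to the flavonol, which is 4.

3. Step 3. The hindered enolic oxygen may attack the only moderately activated fluoroarene too slowly, and the hot flavonolate may degrade oxidatively if traces of oxygen enter. Fallback: setting out from 4, a Chan–Lam coupling with 4-formylphenylboronic acid (Cu(OAc)2, pyridine, 4 Å molecular sieves, CH2Cl2, dry air, rt) should form the same aryl ether at room temperature and come back at 6; no new intermediate is made.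

**Further compounds**

F1 | step 7 | (E)-1-[2,4-bis(benzyloxy)-6-hydroxyphenyl]-3-[4-({5,7-bis(benzyloxy)-2-[4-(benzyloxy)phenyl]-4-oxo-4H-chromen-3-yl}oxy)phenyl]prop-2-en-1-one | O=C(/C=C/c1ccc(Oc2c(-c3ccc(OCc4ccccc4)cc3)oc3cc(OCc4ccccc4)cc(OCc4ccccc4)c3c2=O)cc1)c1c(O)cc(OCc2ccccc2)cc1OCc1ccccc1
F2 | step 7 | racemic 5,7-bis(benzyloxy)-2-[4-({5,7-bis(benzyloxy)-2-[4-(benzyloxy)phenyl]-4-oxo-4H-chromen-3-yl}oxy)phenyl]chroman-4-one | O=C1CC(c2ccc(Oc3c(-c4ccc(OCc5ccccc5)cc4)oc4cc(OCc5ccccc5)cc(OCc5ccccc5)c4c3=O)cc2)Oc2cc(OCc3ccccc3)cc(OCc3ccccc3)c21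
F3 | step 2 | 5,7-bis(benzyloxy)-2-[4-(benzyloxy)phenyl]-4H-chromen-4-one | O=c1cc(-c2ccc(OCc3ccccc3)cc2)oc2cc(OCc3ccccc3)cc(OCc3ccccc3)c12
F4 | step 2 | racemic cis-fused 2,3-epoxide of F3 (2,3-epoxy-5,7-bis(benzyloxy)-2-[4-(benzyloxy)phenyl]chroman-4-one) | O=C1C2OC2(c2ccc(OCc3ccccc3)cc2)Oc2cc(OCc3ccccc3)cc(OCc3ccccc3)c21
F0 | step 3 | none | none
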